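## The problem

The target is a (3R)-isoflavan: a chroman (rings A and C) that carries at C3 an aryl group (ring B), onto which a 2,2-dimethyl-2H-pyran is fused across C2'–C3' through the 2'-oxygen. Its four phenolic oxygens are in three different states: the 5-methyl ether, the free 7- and 4'-hydroxyls, and the 2'-oxygen locked in the pyran. The two oxygens of the resorcinol-type ring B are the hardest pair to tell apart. The only stereocentre is C3, a benzylic methine between two methylene groups. No second stereocentre can relay to it, so its configuration has to come from a catalyst. In return, once set it is robust, because it is not α to a carbonyl group. The electron-rich chromene double bond of the dimethylpyran would not survive catalytic hydrogenation and is at risk under strong acid, so the pyran has to be built after any reductive step and the final deprotection must be mild. The enabling feature is that the 2'-oxygen is ortho to the C1'–C3 bond and can reach C4, which is benzylic to ring A and receives electron density from O1, the 5-methoxy group and the 7-oxygen. A C4–O(2') bond should therefore form readily through a C4 cation and be cut again by hydrogenolysis. The isoflavan is thus the ring-opened form of a cis-pterocarpan, in which C3 is one of two ring-fusion centres that fix each other, and in which the 2'-oxygen stays masked until the pyran needs it.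

## Retrosynthesis

Compound numbers are those of the steps below; isoflavan numbering is used (O1, C2, C3, C4; ring B primed), and pterocarpan numbering (C6a, C11a) for 12.

**Phenols and pyran.** The target 18 is traced back to its bis-MOM ether 17. In 17 the pyran is cut at the O–CMe2 bond and at the C3'–CH= bond, giving the aryl 1,1-dimethylpropargyl ether 15, and from there the 2'-phenol 13 and 3-chloro-3-methylbut-1-yne 14. Condensing an enal with a free resorcinol would have to choose between the 2'- and 4'-oxygens and between rings A and B. The propargyl ether route needs only one free phenol, and in 13 the ortho position C1' is blocked, so the rearrangement can only go to C3'. This asks that the 2'-hydroxyl be the only free phenol in 13.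

**The 2'-phenol.** In 13 the C4–H bond is replaced by a C4–O(2') bond, which leads to the cis-pterocarpan 12. This costs one hydrogenolysis step in the forward direction. It is worth it because the cleavage frees the 2'-oxygen and no other, and because 12 is a rigid bicycle whose two stereocentres depend on each other. The forward step must cut the benzylic C11a–O bond and leave the MOM ethers alone.

**The stereocentre.** In 12 the C11a–O bond and the C6a–H bond are cut together, giving the flat, achiral 2'-hydroxyisoflav-3-ene 11. The neighbouring cut, C3–H alone, would be an asymmetric hydrogenation of an isoflavene with a precious-metal catalyst; it is known and is kept as the fallback. The protonative cyclisation is preferred because it uses the substrate's own 2'-hydroxyl as trap and as hydrogen-bond handle, needs no metal, and gives a bicycle that could in principle be enriched by crystallisation before it is opened. The forward step must deliver the proton to one face of C3.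

**Ring C.** The ether bond O1–C2 of 11 is cut after masking the 2'-hydroxyl as the silyl ether 10. This gives the (Z)-allylic alcohol 9, which is the reduction product of the 3-arylcoumarin 8, itself the silyl ether of 7. The coumarin fixes the Z geometry that the ring closure needs. The silyl group is required because in the free triol the 2'-hydroxyl could close a five-membered ring onto the same carbon.

**The carbon skeleton.** The coumarin 7 is cut at the C3=C4 double bond and at the lactone C–O bond, giving the salicylaldehyde 2 and the benzofuranone 5. A Perkin condensation of the free arylacetic acid in acetic anhydride would leave both ring B oxygens as acetates. In the lactone 5 the 2'-oxygen is held in the ring, and the lactone exchange that forms the coumarin releases it selectively. Aldehyde 2 comes from commercial 1 by MOM protection of the hydroxyl para to the aldehyde. Lactone 5 comes from commercial 3 by lactonisation to 4 and MOM protection.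

## Roads not taken

Alternative 1: Ring C is cut at C4–C4a and O1–C2, and C3 is set by protonation. A chiral primary amine salt would condense with the 2-arylacrolein A3; the phenol A2 would add through its ortho carbon to the iminium methylene; the resulting enamine would be protonated enantioselectively at C3; and the phenol oxygen would close onto the aldehyde to give the lactol A1. The merits are high convergence, a ring B partner that already carries the pyran, and a short route, since only lactol deoxygenation and desilylation remain. The weak points are structural. A2 has three ring positions, each ortho or para to all three oxygens, and only the one between the hydroxyl and the methoxy group leads to the 5-methoxy-7-oxy pattern; a bulky silyl group biases the choice but does not decide it. The new stereocentre of A1 is benzylic and α to a masked aldehyde, so ring-opening of the lactol and enamine formation with the same amine catalyst can racemise it until the lactol is reduced. A3 is a polymerisable acrolein that needs its own synthesis. Removing the lactol oxygen by ionic hydrogenation brings acid to the chromene. This road is clearly shorter and more convergent than the chosen plan. Against that, the chosen plan fixes the ring A oxygen pattern in aldehyde 1, makes a stereocentre that is never α to a carbonyl group, and builds the chromene last.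

Alternative 2: The pyran is cut at three bonds (C2'–O, C3'–C and O–CMe2) and is built late on an isoflavan that already has the stereocentre. Fluoride would turn the ortho-silylaryl triflate A5 into the aryne A6. The carbonyl group of 3-methylbut-2-enal A7 would add across the strained triple bond; the four-membered ring would open to an ortho-quinone methide; and oxa-6π closure would give A4, which is the same compound as 17. The 4'-alkoxy group directs the nucleophilic oxygen to the distal aryne carbon C2', which is the wanted sense, and one operation makes the whole ring. The weak points are these. The road does not address the stereocentre; it needs an enantioenriched isoflavan such as 13 first. A5 requires regioselective silylation at C3' and triflation of the 2'-hydroxyl, which throws away the oxygen that hydrogenolysis delivers and brings it back with A7. The addition at C2' is electronically favoured but sterically opposed by the chroman on C1'. The chosen plan does the same job from 13 in two reliable steps (etherification with 14 and Claisen rearrangement). This alternative is therefore no shorter and no better in regiocontrol, and would be of interest only if a free 2'-phenol were not available.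

Alternative 3: Ring C is cut at C3–C4 and O1–C2. The salicyl alcohol A9, which is two steps from aldehyde 1, would release the ortho-quinone methide A10. The arylacetaldehyde A11, activated as its enamine by a diarylprolinol silyl ether, would add to the methylene of A10, and the phenol oxygen would close onto the iminium carbon to give the lactol A8. The reaction type is established for quinone methides and aldehydes, the ring A oxygen pattern is fixed from the start, and the route is convergent. In precedent for the key step this road is better than the chosen plan, and it is probably shorter. The weak points are these. A10 carries two strong donors and is a sluggish electrophile. A11 is an arylacetaldehyde with a chromene attached; it needs several steps and is prone to self-condensation. As in Alternative 1, the stereocentre is benzylic and α to a latent aldehyde, and the amine catalyst that makes it can also epimerise it. The lactol must again be deoxygenated in the presence of the chromene. The chosen plan sets against this a stereocentre that cannot enolise once formed, two cheap commercial building blocks, and late installation of the acid-sensitive chromene. Its price is a longer sequence and an unproven key step.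

Key step: step 9

Assumption: which antipode of the confined acid gives (6aR,11aR)-12 cannot be predicted with confidence for this substrate; both antipodes are equally accessible, and the one that delivers the 6aR series is used.

Step 1
Reactants: 1 2,4-dihydroxy-6-methoxybenzaldehyde
Product: 2 2-hydroxy-6-methoxy-4-(methoxymethoxy)benzaldehyde
Conditions: MOMCl (1.1 equiv), iPr2NEt, CH2Cl2, 0 °C to rt
Reagents that add atoms: chloromethyl methyl ether, COCCl
Why: O-alkylation of a phenol; the 2-hydroxyl is held in a hydrogen bond to the aldehyde carbonyl and is the poorer nucleophile, so one equivalent of MOMCl should go to the hydroxyl para to the aldehyde, the usual selectivity of 2,4-dihydroxybenzaldehydes.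

Step 2
Reactants: 3 2,4-dihydroxyphenylacetic acid
Product: 4 6-hydroxybenzofuran-2(3H)-one
Conditions: TsOH·H2O (cat.), toluene, reflux, Dean–Stark
Reagents that add atoms: none
Why: Acid-catalysed lactonisation (intramolecular Fischer esterification); only the 2-hydroxyl can reach the carboxyl group, so the two phenols of ring B are told apart without a protecting group.

Step 3
Reactants: 4 6-hydroxybenzofuran-2(3H)-one
Product: 5 6-(methoxymethoxy)benzofuran-2(3H)-one
Conditions: MOMCl (1.1 equiv), iPr2NEt, CH2Cl2, 0 °C
Reagents that add atoms: chloromethyl methyl ether, COCCl
Why: Phenol O-alkylation under a hindered tertiary amine; alkylation of the O–H should be much faster than enolisation of the lactone CH2, and an O-alkylated enol (a ketene acetal) would revert to the lactone on aqueous work-up.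

Step 4
Reactants: 2 2-hydroxy-6-methoxy-4-(methoxymethoxy)benzaldehyde; 5 6-(methoxymethoxy)benzofuran-2(3H)-one
Product: 7 3-[2-hydroxy-4-(methoxymethoxy)phenyl]-5-methoxy-7-(methoxymethoxy)-2H-chromen-2-one, via benzylidene lactone 6 (not isolated)
Conditions: Et3N (2 equiv), MeCN, 80 °C
Reagents that add atoms: none
Why: Amine-mediated Knoevenagel condensation of the acidic lactone CH2 (its enolate is an aromatic benzofuran-2-olate) with the salicylaldehyde, then intramolecular transesterification in which the ring A phenoxide opens the five-membered aryl lactone and forms the conjugated coumarin, a Perkin-type 3-arylcoumarin synthesis. The lactone exchange releases the 2'-phenol and no other.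

Step 5
Reactants: 7 3-[2-hydroxy-4-(methoxymethoxy)phenyl]-5-methoxy-7-(methoxymethoxy)-2H-chromen-2-one
Product: 8 3-[2-(tert-butyldimethylsilyloxy)-4-(methoxymethoxy)phenyl]-5-methoxy-7-(methoxymethoxy)-2H-chromen-2-one
Conditions: TBSCl, imidazole, DMF, rt to 40 °C
Reagents that add atoms: tert-butyldimethylsilyl chloride, CC(C)(C)[Si](C)(C)Cl
Why: Imidazole-promoted silylation of a phenol; the 2'-hydroxyl must be masked because after lactone reduction it would compete with the ring A phenol in the ring closure, and the silyl ether can later be removed by fluoride without touching the MOM ethers.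

Step 6
Reactants: 8 3-[2-(tert-butyldimethylsilyloxy)-4-(methoxymethoxy)phenyl]-5-methoxy-7-(methoxymethoxy)-2H-chromen-2-one
Product: 9 (Z)-2-[2-(tert-butyldimethylsilyloxy)-4-(methoxymethoxy)phenyl]-3-[2-hydroxy-6-methoxy-4-(methoxymethoxy)phenyl]prop-2-en-1-ol
Conditions: iBu2AlH (4 equiv), CH2Cl2, −78 to 0 °C; aq. KNaC4H4O6
Reagents that add atoms: none
Why: 1,2-Reduction of the unsaturated lactone by excess iBu2AlH through the lactol to the allylic alcohol; the double bond keeps the Z geometry imposed by the coumarin ring, and aryl silyl and MOM ethers are inert.

Step 7
Reactants: 9 (Z)-2-[2-(tert-butyldimethylsilyloxy)-4-(methoxymethoxy)phenyl]-3-[2-hydroxy-6-methoxy-4-(methoxymethoxy)phenyl]prop-2-en-1-ol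
Product: 10 tert-butyl{2-[5-methoxy-7-(methoxymethoxy)-2H-chromen-3-yl]-5-(methoxymethoxy)phenoxy}dimethylsilane
Conditions: PPh3, DIAD, THF, 0 °C to rt
Reagents that add atoms: none
Why: Intramolecular Mitsunobu etherification; the only free phenol displaces the activated primary allylic alcohol (6-exo-tet, SN2) while the Z-alkene holds the two ends together, a known way from 3-arylcoumarins to isoflav-3-enes, and no acid is present that could ionise the allylic system.

Step 8
Reactants: 10 tert-butyl{2-[5-methoxy-7-(methoxymethoxy)-2H-chromen-3-yl]-5-(methoxymethoxy)phenoxy}dimethylsilane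
Product: 11 2-[5-methoxy-7-(methoxymethoxy)-2H-chromen-3-yl]-5-(methoxymethoxy)phenol
Conditions: Bu4NF, AcOH (1 equiv each), THF, 0 °C
Reagents that add atoms: none
Why: Fluoride cleavage of an aryl silyl ether; acetic acid buffers the phenoxide so that the electron-rich isoflavene is not exposed to base and air, and the MOM ethers and the double bond are untouched.

Step 9
Reactants: 11 2-[5-methoxy-7-(methoxymethoxy)-2H-chromen-3-yl]-5-(methoxymethoxy)phenol
Product: 12 (6aR,11aR)-1-methoxy-3,9-bis(methoxymethoxy)-6a,11a-dihydro-6H-benzofuro[3,2-c]chromene
Conditions: confined chiral imidodiphosphoric acid (BINOL-derived, bulky 3,3'-aryl groups, 5 mol%), toluene (0.02 M), 4 Å MS, −40 °C; Et3N quench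
Reagents that add atoms: none
Why: Proposed new method: the P–OH of the confined acid should transfer a proton to C3, the β-carbon of the ring A styrene, because the resulting C4 cation is delocalised onto O1, the 5-methoxy oxygen and the 7-oxygen; the cation stays paired with the chiral imidodiphosphate while the 2'-hydroxyl, hydrogen-bonded to the anion, adds to C4. The closest known reaction types are chiral Brønsted acid catalysed asymmetric intramolecular hydroalkoxylation of alkenes and spiroacetalisation of hydroxy enol ethers, and, in racemic form, the acid closure of 2'-hydroxyisoflavan-4-ols to cis-pterocarpans through this same cation; an enantioselective protonation of an isoflav-3-ene has not been shown. The dihydrofuran ring closes by 5-exo-trig capture of the cation (the C4=C4a π bond lies outside the new ring), whereas a concerted addition across C3=C4 would be 5-endo, so protonation has to come first. C6a (the former C3) is set by the face of C3 that receives the proton, which is catalyst control inside the chiral pocket, or by the faster-closing ion pair if proton transfer proves reversible. C11a (the former C4) is set by C6a: the phenol hangs from the C3 aryl group and can reach C4 only on the face that this aryl group occupies, and a trans-fused ring system would be badly strained, so only the cis isomer can form. The step needs enantiofacial selectivity in the proton transfer, protonation at C3 and not at C4, and survival of the MOM ethers. The substrate helps through its three ring A donors, which make C3 the basic site and let a moderately strong acid work at −40 °C without an external nucleophile; through the intramolecular nucleophile, which should outrun dimerisation in dilute solution; and through the 2'-OH, which gives the catalyst a second point of contact.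

Step 10
Reactants: 12 (6aR,11aR)-1-methoxy-3,9-bis(methoxymethoxy)-6a,11a-dihydro-6H-benzofuro[3,2-c]chromene
Product: 13 2-[(3R)-5-methoxy-7-(methoxymethoxy)-3,4-dihydro-2H-chromen-3-yl]-5-(methoxymethoxy)phenol
Conditions: H2 (1 atm), 10% Pd/C, EtOAc/EtOH, rt
Reagents that add atoms: none
Why: Catalytic hydrogenolysis of the benzyl aryl ether bond C11a–O, which is benzylic to the electron-rich ring A; this is the classical conversion of pterocarpans into 2'-hydroxyisoflavans. C6a carries no heteroatom and is not touched, so 6aR becomes 3R while C11a becomes the C4 methylene, and MOM ethers survive neutral conditions.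

Step 11
Reactants: 13 2-[(3R)-5-methoxy-7-(methoxymethoxy)-3,4-dihydro-2H-chromen-3-yl]-5-(methoxymethoxy)phenol; 14 3-chloro-3-methylbut-1-yne
Product: 15 (3R)-5-methoxy-7-(methoxymethoxy)-3-[4-(methoxymethoxy)-2-(2-methylbut-3-yn-2-yloxy)phenyl]-3,4-dihydro-2H-chromene
Conditions: DBU, CuCl2 (1 mol%), MeCN, 0 °C to rt
Reagents that add atoms: none
Why: Copper-catalysed propargylic etherification of a phenol with a tertiary propargylic chloride, the standard entry to aryl 1,1-dimethylpropargyl ethers; the 2'-hydroxyl is the only free OH and the stereocentre is remote from any acidic position.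

Step 12
Reactants: 15 (3R)-5-methoxy-7-(methoxymethoxy)-3-[4-(methoxymethoxy)-2-(2-methylbut-3-yn-2-yloxy)phenyl]-3,4-dihydro-2H-chromene
Product: 17 (3R)-5-methoxy-7-(methoxymethoxy)-3-[5-(methoxymethoxy)-2,2-dimethyl-2H-chromen-8-yl]-3,4-dihydro-2H-chromene, via allenylphenol 16 (not isolated)
Conditions: o-xylene, 140 °C
Reagents that add atoms: none
Why: Aromatic propargyl Claisen rearrangement to C3', the only free ortho position, then tautomerisation to the allenylphenol, 1,5-hydrogen shift and oxa-6π electrocyclisation to the 2,2-dimethylchromene; the 4'-oxygen is capped, so only the 2'-oxygen can close the pyran.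

Step 13
Reactants: 17 (3R)-5-methoxy-7-(methoxymethoxy)-3-[5-(methoxymethoxy)-2,2-dimethyl-2H-chromen-8-yl]-3,4-dihydro-2H-chromene
Product: 18 8-[(3R)-7-hydroxy-5-methoxy-3,4-dihydro-2H-chromen-3-yl]-2,2-dimethyl-2H-chromen-5-ol
Conditions: HCl (2 M aq.), MeOH, 40 °C
Reagents that add atoms: none
Why: Acid-catalysed acetal cleavage (methanolysis) of the two aryl MOM ethers; the aryl methyl ether, the chroman and the non-ionisable C3 stereocentre are stable, and dilute acid at moderate temperature is the usual way to unmask phenols next to a 2,2-dimethylchromene.

Compound list

1 | 2,4-dihydroxy-6-methoxybenzaldehyde | COc1cc(O)cc(O)c1C=O | starting material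
2 | 2-hydroxy-6-methoxy-4-(methoxymethoxy)benzaldehyde | COc1cc(OCOC)cc(O)c1C=O | intermediate
3 | 2,4-dihydroxyphenylacetic acid | OC(=O)Cc1ccc(O)cc1O | starting material
4 | 6-hydroxybenzofuran-2(3H)-one | O=C1Cc2ccc(O)cc2O1 | intermediate
5 | 6-(methoxymethoxy)benzofuran-2(3H)-one | O=C1Cc2ccc(OCOC)cc2O1 | intermediate
6 | 3-[2-hydroxy-6-methoxy-4-(methoxymethoxy)benzylidene]-6-(methoxymethoxy)benzofuran-2(3H)-one (double-bond geometry not defined) | COc1cc(OCOC)cc(O)c1C=C1C(=O)Oc2cc(OCOC)ccc21 | intermediate
7 | 3-[2-hydroxy-4-(methoxymethoxy)phenyl]-5-methoxy-7-(methoxymethoxy)-2H-chromen-2-one | COc1cc(OCOC)cc2oc(=O)c(-c3ccc(OCOC)cc3O)cc12 | intermediate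
8 | 3-[2-(tert-butyldimethylsilyloxy)-4-(methoxymethoxy)phenyl]-5-methoxy-7-(methoxymethoxy)-2H-chromen-2-one | COc1cc(OCOC)cc2oc(=O)c(-c3ccc(OCOC)cc3O[Si](C)(C)C(C)(C)C)cc12 | intermediate
9 | (Z)-2-[2-(tert-butyldimethylsilyloxy)-4-(methoxymethoxy)phenyl]-3-[2-hydroxy-6-methoxy-4-(methoxymethoxy)phenyl]prop-2-en-1-ol | OC/C(=C\c1c(O)cc(OCOC)cc1OC)c1ccc(OCOC)cc1O[Si](C)(C)C(C)(C)C | intermediate
10 | tert-butyl{2-[5-methoxy-7-(methoxymethoxy)-2H-chromen-3-yl]-5-(methoxymethoxy)phenoxy}dimethylsilane | COc1cc(OCOC)cc2c1C=C(c1ccc(OCOC)cc1O[Si](C)(C)C(C)(C)C)CO2 | intermediate
11 | 2-[5-methoxy-7-(methoxymethoxy)-2H-chromen-3-yl]-5-(methoxymethoxy)phenol | COc1cc(OCOC)cc2c1C=C(c1ccc(OCOC)cc1O)CO2 | intermediate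
12 | (6aR,11aR)-1-methoxy-3,9-bis(methoxymethoxy)-6a,11a-dihydro-6H-benzofuro[3,2-c]chromene (cis-pterocarpan) | COc1cc(OCOC)cc2c1[C@@H]1Oc3cc(OCOC)ccc3[C@@H]1CO2 | intermediate
13 | 2-[(3R)-5-methoxy-7-(methoxymethoxy)-3,4-dihydro-2H-chromen-3-yl]-5-(methoxymethoxy)phenol | COc1cc(OCOC)cc2c1C[C@H](c1ccc(OCOC)cc1O)CO2 | intermediate
14 | 3-chloro-3-methylbut-1-yne | C#CC(C)(C)Cl | starting material
15 | (3R)-5-methoxy-7-(methoxymethoxy)-3-[4-(methoxymethoxy)-2-(2-methylbut-3-yn-2-yloxy)phenyl]-3,4-dihydro-2H-chromene | COc1cc(OCOC)cc2c1C[C@H](c1ccc(OCOC)cc1OC(C)(C)C#C)CO2 | intermediate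
16 | 2-[(3R)-5-methoxy-7-(methoxymethoxy)-3,4-dihydro-2H-chromen-3-yl]-5-(methoxymethoxy)-6-(3-methylbuta-1,2-dienyl)phenol | COc1cc(OCOC)cc2c1C[C@H](c1ccc(OCOC)c(C=C=C(C)C)c1O)CO2 | intermediate
17 | (3R)-5-methoxy-7-(methoxymethoxy)-3-[5-(methoxymethoxy)-2,2-dimethyl-2H-chromen-8-yl]-3,4-dihydro-2H-chromene | COc1cc(OCOC)cc2c1C[C@H](c1ccc(OCOC)c3c1OC(C)(C)C=C3)CO2 | intermediate
18 | 8-[(3R)-7-hydroxy-5-methoxy-3,4-dihydro-2H-chromen-3-yl]-2,2-dimethyl-2H-chromen-5-ol | COc1cc(O)cc2c1C[C@H](c1ccc(O)c3c1OC(C)(C)C=C3)CO2 | target

Total step count: 13. Longest linear sequence: 12 steps (from 3 through steps 2 to 13); the ring A branch from 1 joins at step 4.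

Steps least certain to work

Step 9 (key step). Three things are most likely to go wrong.
- Facial selectivity of the proton transfer may be poor, or kinetic control may be lost if the cation sheds the C3 proton and re-enters the cycle through an unselective background pathway.
- Protonation may occur at C4 instead, giving a ring B stabilised C3 cation. This would move the double bond toward the enol ether and lead to an isomeric cyclic acetal.
- The acid may exchange or remove a methoxymethyl group.

Fallback, using known chemistry: set out from 10 and hydrogenate the trisubstituted double bond enantioselectively with a cationic iridium phosphinooxazoline catalyst, [Ir(cod)(L)]B[C6H3(CF3)2]4 (L = chiral phosphinooxazoline, antipode chosen for 3R), under H2 in CH2Cl2. This is a known reaction type for 3-aryl-2H-chromenes. It gives tert-butyl{2-[(3R)-5-methoxy-7-(methoxymethoxy)-3,4-dihydro-2H-chromen-3-yl]-5-(methoxymethoxy)phenoxy}dimethylsilane F1. Desilylation with Bu4NF/AcOH then returns to the route at 13, and steps 8 to 10 are replaced by two steps.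

Step 3. Enolisation of the lactone CH2, which is more acidic than the phenol, may compete with O-alkylation and lead to C-alkylation or to ring-opening oligomers. Fallback: move the protection to after the lactone is gone. Set out from 4 and 2 and condense them under the conditions of step 4 to give 3-(2,4-dihydroxyphenyl)-5-methoxy-7-(methoxymethoxy)-2H-chromen-2-one F2. Then put one MOM group on the unhindered 4'-hydroxyl (MOMCl, iPr2NEt, one equivalent, low temperature); the 2'-hydroxyl is flanked by the coumarin and hydrogen-bonded to its carbonyl. This returns to the route at 7.

Step 4. The aldehyde is deactivated by three oxygen donors, so the condensation may stall, and the phenoxide may open the aryl lactone intermolecularly. Fallback: a Perkin condensation through anhydride activation. Set out from 2 and 5 and heat them in Ac2O/Et3N at 110 °C to give 2-[5-methoxy-7-(methoxymethoxy)-2-oxo-2H-chromen-3-yl]-5-(methoxymethoxy)phenyl acetate F3. Methanolysis of the acetate (K2CO3, MeOH) returns to the route at 7.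

Step 10. Cleavage of the C11a–O bond may be slow in neutral solvent, and adding acid to speed it up would endanger the MOM ethers. Fallback: replace surface hydrogenolysis by electron-transfer cleavage of the benzyl aryl ether with Li in NH3/THF at −78 °C. This sets out from 12, returns at 13 and makes no new compound (F0).

Step 13. The acid may add solvent to the chromene double bond, or oligomerise it, through the ring B stabilised benzylic cation faster than it cleaves the second MOM group. Fallback: exchange the protecting group under aprotic conditions. Set out from 17 and treat it with TMSOTf and 2,2'-bipyridyl in CH2Cl2, which converts aryl MOM ethers into aryl trimethylsilyl ethers without a free Brønsted acid. This gives (3R)-5-methoxy-7-(trimethylsilyloxy)-3-[2,2-dimethyl-5-(trimethylsilyloxy)-2H-chromen-8-yl]-3,4-dihydro-2H-chromene F4. Brief methanolysis (K2CO3, MeOH) returns to the route at 18.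

Further compounds

F1 | step 9 | tert-butyl{2-[(3R)-5-methoxy-7-(methoxymethoxy)-3,4-dihydro-2H-chromen-3-yl]-5-(methoxymethoxy)phenoxy}dimethylsilane | COc1cc(OCOC)cc2c1C[C@H](c1ccc(OCOC)cc1O[Si](C)(C)C(C)(C)C)CO2
F2 | step 3 | 3-(2,4-dihydroxyphenyl)-5-methoxy-7-(methoxymethoxy)-2H-chromen-2-one | COc1cc(OCOC)cc2oc(=O)c(-c3ccc(O)cc3O)cc12
F3 | step 4 | 2-[5-methoxy-7-(methoxymethoxy)-2-oxo-2H-chromen-3-yl]-5-(methoxymethoxy)phenyl acetate | COc1cc(OCOC)cc2oc(=O)c(-c3ccc(OCOC)cc3OC(C)=O)cc12
F0 | step 10 | none | none
F4 | step 13 | (3R)-5-methoxy-7-(trimethylsilyloxy)-3-[2,2-dimethyl-5-(trimethylsilyloxy)-2H-chromen-8-yl]-3,4-dihydro-2H-chromene | COc1cc(O[Si](C)(C)C)cc2c1C[C@H](c1ccc(O[Si](C)(C)C)c3c1OC(C)(C)C=C3)CO2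
A1 | alternative 1 | (3R)-3-[5-(tert-butyldimethylsilyloxy)-2,2-dimethyl-2H-chromen-8-yl]-5-methoxy-7-(triisopropylsilyloxy)-3,4-dihydro-2H-chromen-2-ol (both anomers at C2) | COc1cc(O[Si](C(C)C)(C(C)C)C(C)C)cc2c1C[C@H](c1ccc(O[Si](C)(C)C(C)(C)C)c3c1OC(C)(C)C=C3)C(O)O2
A2 | alternative 1 | 3-methoxy-5-(triisopropylsilyloxy)phenol | COc1cc(O)cc(O[Si](C(C)C)(C(C)C)C(C)C)c1
A3 | alternative 1 | 2-[5-(tert-butyldimethylsilyloxy)-2,2-dimethyl-2H-chromen-8-yl]prop-2-enal | C=C(C=O)c1ccc(O[Si](C)(C)C(C)(C)C)c2c1OC(C)(C)C=C2
A4 | alternative 2 | (3R)-5-methoxy-7-(methoxymethoxy)-3-[5-(methoxymethoxy)-2,2-dimethyl-2H-chromen-8-yl]-3,4-dihydro-2H-chromene | COc1cc(OCOC)cc2c1C[C@H](c1ccc(OCOC)c3c1OC(C)(C)C=C3)CO2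
A5 | alternative 2 | 6-[(3R)-5-methoxy-7-(methoxymethoxy)-3,4-dihydro-2H-chromen-3-yl]-3-(methoxymethoxy)-2-(trimethylsilyl)phenyl trifluoromethanesulfonate | COc1cc(OCOC)cc2c1C[C@H](c1ccc(OCOC)c([Si](C)(C)C)c1OS(=O)(=O)C(F)(F)F)CO2
A6 | alternative 2 | (3R)-5-methoxy-7-(methoxymethoxy)-3-[4-(methoxymethoxy)-2,3-didehydrophenyl]-3,4-dihydro-2H-chromene (aryne) | COc1cc(OCOC)cc2c1C[C@H](C1=CC=C(OCOC)C#C1)CO2
A7 | alternative 2 | 3-methylbut-2-enal | CC(C)=CC=O
A8 | alternative 3 | (3R)-7-(tert-butyldimethylsilyloxy)-3-[5-(tert-butyldimethylsilyloxy)-2,2-dimethyl-2H-chromen-8-yl]-5-methoxy-3,4-dihydro-2H-chromen-2-ol (both anomers at C2) | COc1cc(O[Si](C)(C)C(C)(C)C)cc2c1C[C@H](c1ccc(O[Si](C)(C)C(C)(C)C)c3c1OC(C)(C)C=C3)C(O)O2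
A9 | alternative 3 | 5-(tert-butyldimethylsilyloxy)-2-(hydroxymethyl)-3-methoxyphenol | COc1cc(O[Si](C)(C)C(C)(C)C)cc(O)c1CO
A10 | alternative 3 | 3-(tert-butyldimethylsilyloxy)-5-methoxy-6-methylidenecyclohexa-2,4-dien-1-one | C=C1C(=O)C=C(O[Si](C)(C)C(C)(C)C)C=C1OC
A11 | alternative 3 | 2-[5-(tert-butyldimethylsilyloxy)-2,2-dimethyl-2H-chromen-8-yl]acetaldehyde | O=CCc1ccc(O[Si](C)(C)C(C)(C)C)c2c1OC(C)(C)C=C2
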